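**Overview**

- Retrosynthetic cuts, in order: the two O–benzyl bonds (7-O and 4'-O), then C5–OMe (back to C5–Br), then O1–C8a of ring C, then C3–C4 (aldol, with C4 at the carbinol level), and last the bond from the C2 carbonyl carbon to C1' of ring B.
- Enabling feature: ring A (C4a, C5, C6, C7, C8, C8a) has a local mirror plane through C7 and C4a, because C6 and C8 both carry OMe and C5 and C8a both carry oxygen. A ring A precursor brominated at both future C5 and C8a, made from O-benzylsyringaldehyde, therefore offers two identical carbons for the O1–C8a closure and keeps the twin bromide for the 5-OMe.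
- Forward order: rings A and B are bought (syringaldehyde, 4-benzyloxybromobenzene). The chain is joined at C3–C4, C4 is oxidised, ring C (the only ring made) closes at O1–C8a, C5–Br is exchanged for C5–OMe, and both benzyl groups are removed.
- Stereochemistry: the target has no stereocentre. The two centres of the aldol adduct and the one of the diketone form without control and vanish on oxidation and on formation of the pyranone.

Key step: step 6

Remark: diketone 14 is drawn as the diketo tautomer although it should exist largely as the chelated enol, and 13 and 14 are racemic and used as mixtures; neither point affects a later step.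

**Route**

Step 1
Reactants: 1 1-(benzyloxy)-4-bromobenzene; 2 N,2-dimethoxy-N-methylacetamide
Product: 5 1-[4-(benzyloxy)phenyl]-2-methoxyethan-1-one, via aryl Grignard reagent 3 (not isolated), via magnesium hemiaminal chelate 4 (not isolated)
Conditions: Mg turnings, BrCH2CH2Br (cat.), THF, reflux; then 2, THF, 0 °C to rt; 1 M HCl, 0 °C
Reagents that add atoms: none
Why: Weinreb ketone synthesis, in which the aryl Grignard reagent adds only once to the N-methoxy-N-methylamide because the five-membered magnesium chelate 4 holds the tetrahedral adduct until the acidic quench, while the benzyl ether is inert to magnesium.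

Step 2
Reactants: 6 syringaldehyde (4-hydroxy-3,5-dimethoxybenzaldehyde)
Product: 8 4-(benzyloxy)-3,5-dimethoxybenzaldehyde, via potassium phenoxide 7 (not isolated)
Conditions: BnBr (1.1 equiv), K2CO3 (1.5 equiv), DMF, 60 °C
Reagents that add atoms: benzyl bromide, BrCc1ccccc1
Why: Williamson ether synthesis, in which the phenol, made acidic by the para formyl group, is converted by K2CO3 into phenoxide 7 and benzylated at oxygen by SN2 attack on benzyl bromide, the benzyl group marking the future 7-oxygen for release at the end.

Step 3
Reactants: 8 4-(benzyloxy)-3,5-dimethoxybenzaldehyde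
Product: 10 4-(benzyloxy)-2,6-dibromo-3,5-dimethoxybenzaldehyde, via monobromide 9 (not isolated)
Conditions: Br2 (2.3 equiv), NaOAc (2.5 equiv), AcOH, rt to 50 °C, dark
Reagents that add atoms: bromine, BrBr
Why: Twofold electrophilic aromatic bromination, which should go to completion because C2 and C6 are the only free ring positions and each is ortho to one methoxy group and para to the other, while the trialkoxy ring is far more electron-rich than the phenyl ring of the benzyl group and NaOAc traps HBr so that the benzyl ether is not cleaved.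

Step 4
Reactants: 5 1-[4-(benzyloxy)phenyl]-2-methoxyethan-1-one; 10 4-(benzyloxy)-2,6-dibromo-3,5-dimethoxybenzaldehyde
Product: 13 3-[4-(benzyloxy)-2,6-dibromo-3,5-dimethoxyphenyl]-1-[4-(benzyloxy)phenyl]-3-hydroxy-2-methoxypropan-1-one (racemic syn/anti mixture), via lithium enolate 11 (not isolated), via lithium aldolate 12 (not isolated)
Conditions: LiN(iPr)2 (1.05 equiv), THF, −78 °C; then 10 in THF, −78 °C; AcOH (1.1 equiv) at −78 °C
Reagents that add atoms: none
Why: Directed aldol addition of a preformed lithium enolate, clean in principle because ketone 5 has one enolisable position and aldehyde 10 has none, LiN(iPr)2 does not exchange aryl bromides and the cold acidic quench protonates aldolate 12 before retro-aldol cleavage; the two new stereocentres (the later C3 and C4) form without control and are both destroyed later, so the mixture is carried on as such.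

Step 5
Reactants: 13 aldol adduct (racemic syn/anti mixture)
Product: 14 1-[4-(benzyloxy)-2,6-dibromo-3,5-dimethoxyphenyl]-3-[4-(benzyloxy)phenyl]-2-methoxypropane-1,3-dione (racemic)
Conditions: Dess–Martin periodinane (1.3 equiv), CH2Cl2, 0 °C to rt
Reagents that add atoms: none
Why: Dess–Martin oxidation of the secondary benzylic alcohol under non-basic conditions, which avoids the retro-aldol pathway of basic oxidants and removes the carbinol stereocentre, leaving one centre at C3 that is lost by enolisation.

Step 6
Reactants: 14 1-[4-(benzyloxy)-2,6-dibromo-3,5-dimethoxyphenyl]-3-[4-(benzyloxy)phenyl]-2-methoxypropane-1,3-dione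
Product: 16 7-(benzyloxy)-2-[4-(benzyloxy)phenyl]-5-bromo-3,6,8-trimethoxy-4H-chromen-4-one, via potassium diketonate 15 (not isolated)
Conditions: CuI (10 mol %), 1,10-phenanthroline (20 mol %), K2CO3 (1.5 equiv), dry degassed DMF, 90 °C, argon
Reagents that add atoms: none
Why: This is an Ullmann-type copper-catalysed intramolecular O-arylation, closest to the known closure of 1-(2-bromoaryl)-1,3-diketones to flavones: K2CO3 turns 14 into diketonate 15, which binds monovalent copper, the metal inserts into a C–Br bond ortho to the aroyl carbonyl, and C–O reductive elimination from the trivalent aryl copper enolate forms O1–C8a. Ring C, the six-membered pyranone, closes by attack of the enolate oxygen of the ring B carbonyl on the aryl carbon with the leaving bromide outside the new ring (formally 6-exo-trig). No stereocentre is created, and the uncontrolled centre at C3 disappears as C2=C3 becomes part of the pyranone. Site selectivity is not required, because the mirror plane of the 2,6-dibromoaryl group through its C1 and C4 makes the two C–Br bonds identical, so either closure gives the same product. O-arylation rather than C-arylation is secured by ring size, since bond formation through C3 would need a four-membered ring. Single reaction is secured because the only internal nucleophile is used up in the closure, so the second bromide, now at C5, should stay in place as long as water and reductants are excluded and the temperature is kept moderate.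

Step 7
Reactants: 16 7-(benzyloxy)-2-[4-(benzyloxy)phenyl]-5-bromo-3,6,8-trimethoxy-4H-chromen-4-one
Product: 17 7-(benzyloxy)-2-[4-(benzyloxy)phenyl]-3,5,6,8-tetramethoxy-4H-chromen-4-one
Conditions: NaOMe (5 equiv, 25 wt % in MeOH), CuBr (0.3 equiv), DMF, 105 °C, argon
Reagents that add atoms: sodium methoxide, [Na+].[O-]C
Why: Ullmann-type copper-mediated exchange of an aryl bromide for methoxide, established for bromoflavones, helped here because the C5 bromide lies peri to the C4 carbonyl, which can coordinate copper, while the benzyl and methyl ethers are inert and any methoxide addition at C2 is reversible.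

Step 8
Reactants: 17 7-(benzyloxy)-2-[4-(benzyloxy)phenyl]-3,5,6,8-tetramethoxy-4H-chromen-4-one
Product: 20 7-hydroxy-2-(4-hydroxyphenyl)-3,5,6,8-tetramethoxy-4H-chromen-4-one (target), via 7-O-benzyl monoether 18 (not isolated), via 4'-O-benzyl monoether 19 (not isolated)
Conditions: H2 (1 atm), Pd/C (10 wt % palladium on carbon), EtOAc/MeOH, rt
Reagents that add atoms: none
Why: Catalytic hydrogenolysis of benzyl aryl ethers over palladium, which should cleave both O–benzyl bonds at room temperature and atmospheric pressure while the tetrasubstituted C2=C3 bond of the pyranone and the aryl methyl ethers stay intact if the reaction is stopped once monoethers 18 and 19 are consumed.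

**Compound list**

1 | 1-(benzyloxy)-4-bromobenzene | Brc1ccc(OCc2ccccc2)cc1 | starting material
2 | N,2-dimethoxy-N-methylacetamide | COCC(=O)N(C)OC | starting material
3 | 4-(benzyloxy)phenylmagnesium bromide | Br[Mg]c1ccc(OCc2ccccc2)cc1 | intermediate (not isolated)
4 | bromomagnesium salt of 1-[4-(benzyloxy)phenyl]-2-methoxy-1-[methoxy(methyl)amino]ethan-1-ol (racemic) | COCC(O[Mg]Br)(N(C)OC)c1ccc(OCc2ccccc2)cc1 | intermediate (not isolated)
5 | 1-[4-(benzyloxy)phenyl]-2-methoxyethan-1-one | COCC(=O)c1ccc(OCc2ccccc2)cc1 | intermediate
6 | syringaldehyde (4-hydroxy-3,5-dimethoxybenzaldehyde) | COc1cc(C=O)cc(OC)c1O | starting material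
7 | potassium 4-formyl-2,6-dimethoxyphenoxide | COc1cc(C=O)cc(OC)c1[O-].[K+] | intermediate (not isolated)
8 | 4-(benzyloxy)-3,5-dimethoxybenzaldehyde | COc1cc(C=O)cc(OC)c1OCc1ccccc1 | intermediate
9 | 4-(benzyloxy)-2-bromo-3,5-dimethoxybenzaldehyde | COc1cc(C=O)c(Br)c(OC)c1OCc1ccccc1 | intermediate (not isolated)
10 | 4-(benzyloxy)-2,6-dibromo-3,5-dimethoxybenzaldehyde | COc1c(Br)c(C=O)c(Br)c(OC)c1OCc1ccccc1 | intermediate
11 | lithium (Z)-enolate of ketone 5 | CO/C=C(\[O-])c1ccc(OCc2ccccc2)cc1.[Li+] | intermediate (not isolated)
12 | lithium aldolate of 13 (racemic syn/anti mixture) | COC(C(=O)c1ccc(OCc2ccccc2)cc1)C([O-])c1c(Br)c(OC)c(OCc2ccccc2)c(OC)c1Br.[Li+] | intermediate (not isolated)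
13 | 3-[4-(benzyloxy)-2,6-dibromo-3,5-dimethoxyphenyl]-1-[4-(benzyloxy)phenyl]-3-hydroxy-2-methoxypropan-1-one (racemic syn/anti mixture) | COC(C(=O)c1ccc(OCc2ccccc2)cc1)C(O)c1c(Br)c(OC)c(OCc2ccccc2)c(OC)c1Br | intermediate
14 | 1-[4-(benzyloxy)-2,6-dibromo-3,5-dimethoxyphenyl]-3-[4-(benzyloxy)phenyl]-2-methoxypropane-1,3-dione (racemic) | COC(C(=O)c1ccc(OCc2ccccc2)cc1)C(=O)c1c(Br)c(OC)c(OCc2ccccc2)c(OC)c1Br | intermediate
15 | potassium diketonate of 14 (one resonance form, enolate oxygen on the ring B side) | CO/C(C(=O)c1c(Br)c(OC)c(OCc2ccccc2)c(OC)c1Br)=C(/[O-])c1ccc(OCc2ccccc2)cc1.[K+] | intermediate (not isolated)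
16 | 7-(benzyloxy)-2-[4-(benzyloxy)phenyl]-5-bromo-3,6,8-trimethoxy-4H-chromen-4-one | COc1c(-c2ccc(OCc3ccccc3)cc2)oc2c(OC)c(OCc3ccccc3)c(OC)c(Br)c2c1=O | intermediate
17 | 7-(benzyloxy)-2-[4-(benzyloxy)phenyl]-3,5,6,8-tetramethoxy-4H-chromen-4-one | COc1c(-c2ccc(OCc3ccccc3)cc2)oc2c(OC)c(OCc3ccccc3)c(OC)c(OC)c2c1=O | intermediate
18 | 7-(benzyloxy)-2-(4-hydroxyphenyl)-3,5,6,8-tetramethoxy-4H-chromen-4-one | COc1c(-c2ccc(O)cc2)oc2c(OC)c(OCc3ccccc3)c(OC)c(OC)c2c1=O | intermediate (not isolated)
19 | 2-[4-(benzyloxy)phenyl]-7-hydroxy-3,5,6,8-tetramethoxy-4H-chromen-4-one | COc1c(-c2ccc(OCc3ccccc3)cc2)oc2c(OC)c(O)c(OC)c(OC)c2c1=O | intermediate (not isolated)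
20 | 7-hydroxy-2-(4-hydroxyphenyl)-3,5,6,8-tetramethoxy-4H-chromen-4-one (4',7-dihydroxy-3,5,6,8-tetramethoxyflavone) | COc1c(O)c(OC)c2oc(-c3ccc(O)cc3)c(OC)c(=O)c2c1OC | target

**Step count**

Total step count: 8. Longest linear sequence: 7 steps (steps 2 to 8, from syringaldehyde 6).

**Steps most likely to fail**

Step 6 (key step). Process at risk: once O1–C8a has formed, copper may go on to insert into the remaining C–Br bond, which now lies peri to the pyranone carbonyl, so that the bromine is lost by reduction or exchanged by adventitious hydroxide. Retro-Claisen cleavage of the diketonate before insertion is the second danger. The fallback gives up the twin-bromide design and puts the C5 oxygen in place before ring closure, so that the closing substrate carries a single halide. It sets out from aldehyde 8 and rejoins the route at 17, so that steps 6 and 7 are both replaced. NBS (1.05 equiv, MeCN, rt) should stop the bromination at monobromide 9, which is isolated in this variant. Exchange of its bromide with NaOMe and CuBr (DMF/MeOH, 100 °C) should give 4-(benzyloxy)-2,3,5-trimethoxybenzaldehyde F1. NBS bromination of the one free ring position should give 4-(benzyloxy)-2-bromo-3,5,6-trimethoxybenzaldehyde F2. Addition of lithium enolate 11 under the conditions of step 4 should give the aldol adduct 3-[4-(benzyloxy)-2-bromo-3,5,6-trimethoxyphenyl]-1-[4-(benzyloxy)phenyl]-3-hydroxy-2-methoxypropan-1-one F3. Dess–Martin oxidation should give the diketone 1-[4-(benzyloxy)-2-bromo-3,5,6-trimethoxyphenyl]-3-[4-(benzyloxy)phenyl]-2-methoxypropane-1,3-dione F4. The CuI/1,10-phenanthroline/K2CO3 closure of step 6, now with one bromide only, should form O1–C8a and deliver 17 directly.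

Step 7. Process at risk: reductive loss of bromine outpacing the exchange at a carbon flanked by the C6 methoxy group and C4a, or methoxide adding at C2 and opening the pyranone ring at the temperature needed. The fallback splits the step into hydroxylation and methylation; it sets out from 16 and rejoins at 17. Palladium-catalysed hydroxylation (Pd2(dba)3, tBuXPhos, KOH, 1,4-dioxane/H2O, 90 °C, acidic work-up) should give 7-(benzyloxy)-2-[4-(benzyloxy)phenyl]-5-hydroxy-3,6,8-trimethoxy-4H-chromen-4-one F5. O-Methylation of this hydrogen-bonded 5-hydroxyl (MeI, K2CO3, DMF, 50 °C) should then give 17.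

Step 4. Process at risk: slow addition to a carbonyl group shielded by two ortho bromines, and retro-aldol reversal of the crowded aldolate 12 on warming, which would return 5 and 10. The fallback makes C3–C4 by irreversible C-acylation at the diketone oxidation level; it sets out from aldehyde 10 and rejoins at diketone 14, which makes step 5 unnecessary. Pinnick oxidation (NaClO2, NaH2PO4, 2-methyl-2-butene, tBuOH/H2O) should give 4-(benzyloxy)-2,6-dibromo-3,5-dimethoxybenzoic acid F6. Oxalyl chloride with catalytic DMF in CH2Cl2 should give 4-(benzyloxy)-2,6-dibromo-3,5-dimethoxybenzoyl chloride F7. Claisen-type acylation of lithium enolate 11, generated from ketone 5 with LiN(SiMe3)2 (2.2 equiv, THF, −78 °C to 0 °C), should give 14 after acidic work-up.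

**Further compounds**

F1 | step 6 | 4-(benzyloxy)-2,3,5-trimethoxybenzaldehyde | COc1cc(C=O)c(OC)c(OC)c1OCc1ccccc1
F2 | step 6 | 4-(benzyloxy)-2-bromo-3,5,6-trimethoxybenzaldehyde | COc1c(Br)c(C=O)c(OC)c(OC)c1OCc1ccccc1
F3 | step 6 | 3-[4-(benzyloxy)-2-bromo-3,5,6-trimethoxyphenyl]-1-[4-(benzyloxy)phenyl]-3-hydroxy-2-methoxypropan-1-one (racemic syn/anti mixture) | COC(C(=O)c1ccc(OCc2ccccc2)cc1)C(O)c1c(Br)c(OC)c(OCc2ccccc2)c(OC)c1OC
F4 | step 6 | 1-[4-(benzyloxy)-2-bromo-3,5,6-trimethoxyphenyl]-3-[4-(benzyloxy)phenyl]-2-methoxypropane-1,3-dione (racemic) | COC(C(=O)c1ccc(OCc2ccccc2)cc1)C(=O)c1c(Br)c(OC)c(OCc2ccccc2)c(OC)c1OC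
F5 | step 7 | 7-(benzyloxy)-2-[4-(benzyloxy)phenyl]-5-hydroxy-3,6,8-trimethoxy-4H-chromen-4-one | COc1c(-c2ccc(OCc3ccccc3)cc2)oc2c(OC)c(OCc3ccccc3)c(OC)c(O)c2c1=O
F6 | step 4 | 4-(benzyloxy)-2,6-dibromo-3,5-dimethoxybenzoic acid | COc1c(Br)c(C(=O)O)c(Br)c(OC)c1OCc1ccccc1
F7 | step 4 | 4-(benzyloxy)-2,6-dibromo-3,5-dimethoxybenzoyl chloride | COc1c(Br)c(C(=O)Cl)c(Br)c(OC)c1OCc1ccccc1
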